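A direct plan would assemble the C1–C10 keto acid A1 from a β-keto imide and an aldehyde taken from meso-2,4-dimethylglutaric anhydride, esterify it with a C11–C13 alkenol, and close the ring at C10–C11 by a SmI2-mediated Reformatsky-type aldol reaction of the bromo keto aldehyde A2.
Its weakest steps would be:
(a) the ring-closing aldol, which would have to create C10 and C11 in a 14-membered transition state with no proven control element, on an elimination-prone β-acyloxy aldehyde;
(b) the regioselective bromination at C10, which would need kinetic enolisation away from the C8 methine and the C2 ester position without epimerisation;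
(c) the four-step oxidation-state shuffle from the anhydride to the aldehyde, which would add length but no complexity.

The new route rests on a disconnection at C7, the only unsubstituted ring carbon. A C7=C8 double bond that is absent from the target is made on purpose by ring-closing metathesis of an ester-linked diene. Its two alkenes arise for free from the carbonyl additions that set C5/C6 (crotylation) and C10/C11 (aldol of an isopropenyl ketone). One operation closes the 14-membered ring with no enolate, halide or aldehyde at the closure site, and leaves C8 latent; it is then set from C5–OH and C6 by hydroxyl-directed hydrogenation. No ring-closing aldol, no regioselective bromination and no oxidation-state shuffle remain.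

Key step: step 15

Remark: locants in the comments follow the macrolide numbering (C1 = lactone carbonyl, C13 = oxygen-bearing ring carbon); δ-hydroxy ketones such as 21 and 27 may equilibrate with cyclic hemiketal forms, and the open forms are drawn.

Step 1
Reactants: 1 (R)-4-benzyl-3-propanoyl-1,3-oxazolidin-2-one; 2 methacrolein
Product: 4 (R)-4-benzyl-3-[(2R,3R)-3-hydroxy-2,4-dimethylpent-4-enoyl]-1,3-oxazolidin-2-one, via boron enolate 3 (not isolated)
Conditions: Bu2BOTf, iPr2NEt, CH2Cl2, −78 → 0 °C; 2, −78 → 0 °C; pH 7 buffer, MeOH, H2O2, 0 °C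
Reagents that add atoms: none
Why: Evans syn-aldol reaction: the (Z)-dibutylboron enolate adds to methacrolein through a Zimmerman–Traxler chair on the face away from the benzyl group, which sets C2 and C3 with the 2,3-syn relation, and the isopropenyl group carries the future C4 and C5.

Step 2
Reactants: 4 (R)-4-benzyl-3-[(2R,3R)-3-hydroxy-2,4-dimethylpent-4-enoyl]-1,3-oxazolidin-2-one
Product: 5 (R)-4-benzyl-3-[(2R,3R)-3-[(tert-butyldimethylsilyl)oxy]-2,4-dimethylpent-4-enoyl]-1,3-oxazolidin-2-one
Conditions: TBSOTf, 2,6-lutidine, CH2Cl2, −78 → 0 °C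
Reagents that add atoms: tert-butyldimethylsilyl trifluoromethanesulfonate, CC(C)(C)[Si](C)(C)OS(=O)(=O)C(F)(F)F
Why: Silylation with a silyl triflate and a hindered pyridine base protects the C3 hydroxyl without retro-aldol cleavage or epimerisation, and the bulky allylic silyl ether is the control element of the next step.

Step 3
Reactants: 5 (R)-4-benzyl-3-[(2R,3R)-3-[(tert-butyldimethylsilyl)oxy]-2,4-dimethylpent-4-enoyl]-1,3-oxazolidin-2-one
Product: 7 (R)-4-benzyl-3-[(2R,3S,4R)-3-[(tert-butyldimethylsilyl)oxy]-5-hydroxy-2,4-dimethylpentanoyl]-1,3-oxazolidin-2-one, via alkyl catecholboronate 6 (not isolated)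
Conditions: catecholborane, RhCl(PPh3)3 (cat.), THF, 0 °C → rt; then pH 7 buffer, EtOH, H2O2, 0 °C
Reagents that add atoms: hydrogen peroxide, OO
Why: Rhodium-catalysed hydroboration of a 1,1-disubstituted allylic silyl ether with catecholborane is anti-Markovnikov and syn-selective (the reverse of the uncatalysed reaction), which sets C4 with the 3,4-syn relation; buffered oxidation spares the imide, and the δ-hydroxy imide is used at once so that it cannot lactonise.

Step 4
Reactants: 7 (R)-4-benzyl-3-[(2R,3S,4R)-3-[(tert-butyldimethylsilyl)oxy]-5-hydroxy-2,4-dimethylpentanoyl]-1,3-oxazolidin-2-one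
Product: 8 (R)-4-benzyl-3-[(2R,3S,4S)-3-[(tert-butyldimethylsilyl)oxy]-2,4-dimethyl-5-oxopentanoyl]-1,3-oxazolidin-2-one
Conditions: Dess–Martin periodinane, NaHCO3, CH2Cl2, 0 °C → rt
Reagents that add atoms: none
Why: Dess–Martin oxidation under buffered, non-basic conditions should give the α-methyl aldehyde without epimerisation at C4 and leaves the imide and the silyl ether untouched.

Step 5
Reactants: 8 (R)-4-benzyl-3-[(2R,3S,4S)-3-[(tert-butyldimethylsilyl)oxy]-2,4-dimethyl-5-oxopentanoyl]-1,3-oxazolidin-2-one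
Product: 9 (R)-4-benzyl-3-[(2R,3S,4R,5S,6S)-3-[(tert-butyldimethylsilyl)oxy]-5-hydroxy-2,4,6-trimethyloct-7-enoyl]-1,3-oxazolidin-2-one
Conditions: trans-2-butene, n-BuLi, KOtBu, THF, −78 → −45 °C; (−)-Ipc2BOMe, −78 °C; BF3·OEt2; then 8, −78 °C; pH 7 buffer, MeOH, H2O2, 0 °C → rt
Reagents that add atoms: trans-2-butene (delivered as its (E)-crotyldiisopinocampheylborane), C/C=C/C
Why: Brown asymmetric crotylboration: the (E)-crotylborane reacts through a closed six-membered chair, so E geometry gives the 5,6-anti relation, and the face preference of the reagent made from (+)-α-pinene coincides with Felkin attack on the α-methyl aldehyde (4,5-syn), which sets C5 (S) and C6 (S) and delivers the vinyl group that becomes C7; buffered peroxide work-up spares the imide.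

Step 6
Reactants: 9 (R)-4-benzyl-3-[(2R,3S,4R,5S,6S)-3-[(tert-butyldimethylsilyl)oxy]-5-hydroxy-2,4,6-trimethyloct-7-enoyl]-1,3-oxazolidin-2-one
Product: 10 (R)-4-benzyl-3-[(2R,3S,4R,5S,6S)-3-[(tert-butyldimethylsilyl)oxy]-2,4,6-trimethyl-5-[(triethylsilyl)oxy]oct-7-enoyl]-1,3-oxazolidin-2-one
Conditions: TESOTf, 2,6-lutidine, CH2Cl2, −78 °C
Reagents that add atoms: triethylsilyl trifluoromethanesulfonate, CC[Si](CC)(CC)OS(=O)(=O)C(F)(F)F
Why: Prompt silylation of the hindered C5 hydroxyl blocks lactonisation onto the imide and installs the one silyl ether that can later be removed selectively beside two tert-butyldimethylsilyl ethers.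

Step 7
Reactants: 10 (R)-4-benzyl-3-[(2R,3S,4R,5S,6S)-3-[(tert-butyldimethylsilyl)oxy]-2,4,6-trimethyl-5-[(triethylsilyl)oxy]oct-7-enoyl]-1,3-oxazolidin-2-one
Product: 12 (2R,3S,4R,5S,6S)-3-[(tert-butyldimethylsilyl)oxy]-2,4,6-trimethyl-5-[(triethylsilyl)oxy]oct-7-enoic acid, via peroxy acid 11 (not isolated)
Conditions: LiOH, H2O2, THF/H2O, 0 °C; aq. Na2SO3; then cold dilute HCl to pH 4
Reagents that add atoms: hydrogen peroxide (as LiOOH), OO
Why: Hydroperoxide cleavage of an N-acyl oxazolidinone: LiOOH attacks the exocyclic carbonyl of the hindered imide and sulfite reduces the peracid, so the silyl ethers, the terminal alkene and the C2 configuration should be unaffected.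

Step 8
Reactants: 13 acetaldehyde
Product: 14 (2R,3R)-3-methylpent-4-en-2-ol
Conditions: cis-2-butene, n-BuLi, KOtBu, THF, −78 → −45 °C; (−)-Ipc2BOMe, −78 °C; BF3·OEt2; then 13, −78 °C; NaOH, H2O2
Reagents that add atoms: cis-2-butene (delivered as its (Z)-crotyldiisopinocampheylborane), C/C=C\C
Why: Brown asymmetric crotylboration: the (Z)-crotylborane adds through a closed chair, so Z geometry gives the 12,13-syn relation and the isopinocampheyl groups derived from (+)-α-pinene select the aldehyde face that gives C13 (R) and C12 (R in 14).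

Step 9
Reactants: 14 (2R,3R)-3-methylpent-4-en-2-ol
Product: 15 1-methoxy-4-({[(2R,3R)-3-methylpent-4-en-2-yl]oxy}methyl)benzene
Conditions: NaH, 4-methoxybenzyl chloride, Bu4NI (cat.), THF/DMF, 0 °C → rt
Reagents that add atoms: 4-methoxybenzyl chloride, COc1ccc(CCl)cc1
Why: Williamson etherification of the sodium alkoxide protects the C13 oxygen as an ether that survives ozonolysis, enolborination and silylation and is later removed oxidatively beside silyl ethers; no stereocentre is involved.

Step 10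
Reactants: 15 1-methoxy-4-({[(2R,3R)-3-methylpent-4-en-2-yl]oxy}methyl)benzene
Product: 16 (2S,3R)-3-[(4-methoxybenzyl)oxy]-2-methylbutanal
Conditions: O3, CH2Cl2, −78 °C (to the first trace of excess ozone); then PPh3, −78 °C → rt
Reagents that add atoms: ozone, [O-][O+]=O
Why: Ozonolysis with reductive work-up cleaves the terminal alkene, which reacts faster than the electron-rich arene, to the α-methyl aldehyde without touching C12, and the aldehyde is used directly.

Step 11
Reactants: 17 2-methylpent-1-en-3-one; 16 (2S,3R)-3-[(4-methoxybenzyl)oxy]-2-methylbutanal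
Product: 19 (4R,5S,6R,7R)-5-hydroxy-7-[(4-methoxybenzyl)oxy]-2,4,6-trimethyloct-1-en-3-one, via boron enolate 18 (not isolated)
Conditions: Bu2BOTf, iPr2NEt, Et2O, −78 °C; then 16, −78 → −20 °C; pH 7 buffer, MeOH, H2O2, 0 °C
Reagents that add atoms: none
Why: Boron-mediated syn-aldol reaction: the ketone can enolise only on its ethyl side, the (Z)-enolborinate adds through a Zimmerman–Traxler chair (10,11-syn), and the anti-Felkin preference of (Z)-enolates towards α-methyl aldehydes gives the 11,12-anti relation, which sets C10 (R) and C11 (S) while the isopropenyl ketone is carried on as the second metathesis partner.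

Step 12
Reactants: 19 (4R,5S,6R,7R)-5-hydroxy-7-[(4-methoxybenzyl)oxy]-2,4,6-trimethyloct-1-en-3-one
Product: 20 (4R,5S,6S,7R)-5-[(tert-butyldimethylsilyl)oxy]-7-[(4-methoxybenzyl)oxy]-2,4,6-trimethyloct-1-en-3-one
Conditions: TBSOTf, 2,6-lutidine, CH2Cl2, −78 °C
Reagents that add atoms: tert-butyldimethylsilyl trifluoromethanesulfonate, CC(C)(C)[Si](C)(C)OS(=O)(=O)C(F)(F)F
Why: Low-temperature silylation of the β-hydroxy ketone protects C11–OH before the C13 oxygen is released, so that only one hydroxyl is free at the esterification; no stereocentre is involved.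

Step 13
Reactants: 20 (4R,5S,6S,7R)-5-[(tert-butyldimethylsilyl)oxy]-7-[(4-methoxybenzyl)oxy]-2,4,6-trimethyloct-1-en-3-one
Product: 21 (4R,5S,6S,7R)-5-[(tert-butyldimethylsilyl)oxy]-7-hydroxy-2,4,6-trimethyloct-1-en-3-one
Conditions: DDQ, CH2Cl2/pH 7 buffer, 0 °C
Reagents that add atoms: none
Why: Oxidative cleavage of the 4-methoxybenzyl ether by DDQ (hydride abstraction, then hydrolysis of the oxocarbenium ion) frees C13–OH without affecting the silyl ether or the electron-poor enone.

Step 14
Reactants: 12 (2R,3S,4R,5S,6S)-3-[(tert-butyldimethylsilyl)oxy]-2,4,6-trimethyl-5-[(triethylsilyl)oxy]oct-7-enoic acid; 21 (4R,5S,6S,7R)-5-[(tert-butyldimethylsilyl)oxy]-7-hydroxy-2,4,6-trimethyloct-1-en-3-one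
Product: 23 (2R,3S,4S,5R)-4-[(tert-butyldimethylsilyl)oxy]-3,5,7-trimethyl-6-oxooct-7-en-2-yl (2R,3S,4R,5S,6S)-3-[(tert-butyldimethylsilyl)oxy]-2,4,6-trimethyl-5-[(triethylsilyl)oxy]oct-7-enoate, via mixed anhydride 22 (not isolated)
Conditions: 2,4,6-Cl3C6H2COCl, Et3N, THF, rt; then 21, DMAP, toluene, rt → 40 °C
Reagents that add atoms: none
Why: Yamaguchi esterification: DMAP attacks the mixed anhydride at the aliphatic carbonyl and the acylpyridinium ion acylates the hindered C13 hydroxyl with retention at C13 and, as usual for this method, without epimerisation at C2.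

Step 15
Reactants: 23 (2R,3S,4S,5R)-4-[(tert-butyldimethylsilyl)oxy]-3,5,7-trimethyl-6-oxooct-7-en-2-yl (2R,3S,4R,5S,6S)-3-[(tert-butyldimethylsilyl)oxy]-2,4,6-trimethyl-5-[(triethylsilyl)oxy]oct-7-enoate
Product: 24 (7E)-3,11-bis-O-(tert-butyldimethylsilyl)-5-O-(triethylsilyl)-7,8-didehydro-8,8a-deoxyoleandolide
Conditions: second-generation Hoveyda–Grubbs catalyst RuCl2(H2IMes)(=CH-C6H4-2-OiPr) (15 mol %), 1,4-benzoquinone (cat.), toluene (1 mM), 90 °C, argon purge
Reagents that add atoms: none
Why: Olefin metathesis by the [2+2] cycloaddition/cycloreversion sequence: the ruthenium benzylidene should first exchange with the monosubstituted C6 vinyl group (the isopropenyl ketone is too hindered and electron-poor to initiate), the C7 alkylidene then adds within the molecule to the C8 isopropenyl group, and the metallacyclobutane collapses to the C7=C8 bond and a ruthenium methylidene that releases ethene. The closest known reaction type is macrocyclic ring-closing metathesis to trisubstituted (E)-2-methyl enoates and enones with N-heterocyclic-carbene ruthenium catalysts, the intramolecular counterpart of the cross-metathesis of terminal alkenes with methacrylate-type partners. The ring is closed in the 14-membered mode at its only methylene position, with the new alkene inside the ring, and loss of ethene from the hot, purged solution makes the closure irreversible. No stereocentre is formed; the (E) geometry, with C6 cis to the C8 methyl and trans to the C9 carbonyl, is the one expected for a conjugated trisubstituted enone in a ring of this size, and it is the geometry that the later directed hydrogenation needs in order to translate C6 into C8. The step needs ring closure instead of oligomerisation and no double-bond migration: high dilution, the s-trans ester and the turns imposed by the methyl-bearing backbone and its silyl ethers favour folded conformers, benzoquinone suppresses isomerisation by ruthenium hydrides, and the substrate holds no third alkene.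

Step 16
Reactants: 24 (7E)-3,11-bis-O-(tert-butyldimethylsilyl)-5-O-(triethylsilyl)-7,8-didehydro-8,8a-deoxyoleandolide
Product: 25 (7E)-3,11-bis-O-(tert-butyldimethylsilyl)-7,8-didehydro-8,8a-deoxyoleandolide
Conditions: PPTS (cat.), MeOH/CH2Cl2, 0 °C → rt
Reagents that add atoms: none
Why: Acid-catalysed methanolysis cleaves a secondary triethylsilyl ether far faster than tert-butyldimethylsilyl ethers, so only C5–OH is freed, and the (E)-alkene in the ring rules out a 5,9-hemiketal at this stage; no stereocentre is involved.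

Step 17
Reactants: 25 (7E)-3,11-bis-O-(tert-butyldimethylsilyl)-7,8-didehydro-8,8a-deoxyoleandolide
Product: 26 3,11-bis-O-(tert-butyldimethylsilyl)-8,8a-deoxyoleandolide
Conditions: [Rh(nbd)(Ph2P(CH2)4PPh2)]BF4 (cat.), H2 (50 bar), CH2Cl2, rt
Reagents that add atoms: none
Why: Hydroxyl-directed hydrogenation with a cationic rhodium catalyst: the homoallylic C5 hydroxyl binds rhodium, A(1,3) strain between the C8 methyl and the C6 substituents holds the C6–H bond in the alkene plane, and both hydrogens are delivered to the alkene face syn to C5, which sets C8 (R) with the 6,8-syn relation; the silylated C3 and C11 oxygens cannot compete as directing groups.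

Step 18
Reactants: 26 3,11-bis-O-(tert-butyldimethylsilyl)-8,8a-deoxyoleandolide
Product: 27 8,8a-deoxyoleandolide
Conditions: HF·pyridine, pyridine, THF, 0 °C → rt
Reagents that add atoms: none
Why: Fluoride-mediated desilylation under buffered, mildly acidic conditions should remove both silyl ethers without retro-aldol cleavage, dehydration of the β-hydroxy ketone or acyl migration; no stereocentre is involved.

Compound list
1 | (R)-4-benzyl-3-propanoyl-1,3-oxazolidin-2-one | CCC(=O)N1[C@H](Cc2ccccc2)COC1=O | starting material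
2 | methacrolein | CC(=C)C=O | starting material
3 | (Z)-dibutylboron enolate of 1 | C/C=C(\OB(CCCC)CCCC)N1[C@H](Cc2ccccc2)COC1=O | intermediate (not isolated)
4 | (R)-4-benzyl-3-[(2R,3R)-3-hydroxy-2,4-dimethylpent-4-enoyl]-1,3-oxazolidin-2-one | O=C(N1[C@H](Cc2ccccc2)COC1=O)[C@H](C)[C@@H](O)C(C)=C | intermediate
5 | (R)-4-benzyl-3-[(2R,3R)-3-[(tert-butyldimethylsilyl)oxy]-2,4-dimethylpent-4-enoyl]-1,3-oxazolidin-2-one | O=C(N1[C@H](Cc2ccccc2)COC1=O)[C@H](C)[C@@H](O[Si](C)(C)C(C)(C)C)C(C)=C | intermediate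
6 | (R)-4-benzyl-3-[(2R,3S,4R)-5-(1,3,2-benzodioxaborol-2-yl)-3-[(tert-butyldimethylsilyl)oxy]-2,4-dimethylpentanoyl]-1,3-oxazolidin-2-one | O=C(N1[C@H](Cc2ccccc2)COC1=O)[C@H](C)[C@@H](O[Si](C)(C)C(C)(C)C)[C@H](C)CB1Oc2ccccc2O1 | intermediate (not isolated)
7 | (R)-4-benzyl-3-[(2R,3S,4R)-3-[(tert-butyldimethylsilyl)oxy]-5-hydroxy-2,4-dimethylpentanoyl]-1,3-oxazolidin-2-one | O=C(N1[C@H](Cc2ccccc2)COC1=O)[C@H](C)[C@@H](O[Si](C)(C)C(C)(C)C)[C@H](C)CO | intermediate
8 | (R)-4-benzyl-3-[(2R,3S,4S)-3-[(tert-butyldimethylsilyl)oxy]-2,4-dimethyl-5-oxopentanoyl]-1,3-oxazolidin-2-one | O=C(N1[C@H](Cc2ccccc2)COC1=O)[C@H](C)[C@@H](O[Si](C)(C)C(C)(C)C)[C@H](C)C=O | intermediate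
9 | (R)-4-benzyl-3-[(2R,3S,4R,5S,6S)-3-[(tert-butyldimethylsilyl)oxy]-5-hydroxy-2,4,6-trimethyloct-7-enoyl]-1,3-oxazolidin-2-one | O=C(N1[C@H](Cc2ccccc2)COC1=O)[C@H](C)[C@@H](O[Si](C)(C)C(C)(C)C)[C@H](C)[C@@H](O)[C@@H](C)C=C | intermediate
10 | (R)-4-benzyl-3-[(2R,3S,4R,5S,6S)-3-[(tert-butyldimethylsilyl)oxy]-2,4,6-trimethyl-5-[(triethylsilyl)oxy]oct-7-enoyl]-1,3-oxazolidin-2-one | O=C(N1[C@H](Cc2ccccc2)COC1=O)[C@H](C)[C@@H](O[Si](C)(C)C(C)(C)C)[C@H](C)[C@@H](O[Si](CC)(CC)CC)[C@@H](C)C=C | intermediate
11 | peroxy acid corresponding to 12 | OOC(=O)[C@H](C)[C@@H](O[Si](C)(C)C(C)(C)C)[C@H](C)[C@@H](O[Si](CC)(CC)CC)[C@@H](C)C=C | intermediate (not isolated)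
12 | (2R,3S,4R,5S,6S)-3-[(tert-butyldimethylsilyl)oxy]-2,4,6-trimethyl-5-[(triethylsilyl)oxy]oct-7-enoic acid | OC(=O)[C@H](C)[C@@H](O[Si](C)(C)C(C)(C)C)[C@H](C)[C@@H](O[Si](CC)(CC)CC)[C@@H](C)C=C | intermediate
13 | acetaldehyde | CC=O | starting material
14 | (2R,3R)-3-methylpent-4-en-2-ol | C=C[C@@H](C)[C@@H](C)O | intermediate
15 | 1-methoxy-4-({[(2R,3R)-3-methylpent-4-en-2-yl]oxy}methyl)benzene | C=C[C@@H](C)[C@@H](C)OCc1ccc(OC)cc1 | intermediate
16 | (2S,3R)-3-[(4-methoxybenzyl)oxy]-2-methylbutanal | O=C[C@@H](C)[C@@H](C)OCc1ccc(OC)cc1 | intermediate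
17 | 2-methylpent-1-en-3-one | CCC(=O)C(C)=C | starting material
18 | (Z)-dibutylboron enolate of 17 | C/C=C(\OB(CCCC)CCCC)C(C)=C | intermediate (not isolated)
19 | (4R,5S,6R,7R)-5-hydroxy-7-[(4-methoxybenzyl)oxy]-2,4,6-trimethyloct-1-en-3-one | C=C(C)C(=O)[C@H](C)[C@@H](O)[C@@H](C)[C@@H](C)OCc1ccc(OC)cc1 | intermediate
20 | (4R,5S,6S,7R)-5-[(tert-butyldimethylsilyl)oxy]-7-[(4-methoxybenzyl)oxy]-2,4,6-trimethyloct-1-en-3-one | C=C(C)C(=O)[C@H](C)[C@@H](O[Si](C)(C)C(C)(C)C)[C@@H](C)[C@@H](C)OCc1ccc(OC)cc1 | intermediate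
21 | (4R,5S,6S,7R)-5-[(tert-butyldimethylsilyl)oxy]-7-hydroxy-2,4,6-trimethyloct-1-en-3-one | C=C(C)C(=O)[C@H](C)[C@@H](O[Si](C)(C)C(C)(C)C)[C@@H](C)[C@@H](C)O | intermediate
22 | mixed anhydride of 12 with 2,4,6-trichlorobenzoic acid | O=C(OC(=O)c1c(Cl)cc(Cl)cc1Cl)[C@H](C)[C@@H](O[Si](C)(C)C(C)(C)C)[C@H](C)[C@@H](O[Si](CC)(CC)CC)[C@@H](C)C=C | intermediate (not isolated)
23 | (2R,3S,4S,5R)-4-[(tert-butyldimethylsilyl)oxy]-3,5,7-trimethyl-6-oxooct-7-en-2-yl (2R,3S,4R,5S,6S)-3-[(tert-butyldimethylsilyl)oxy]-2,4,6-trimethyl-5-[(triethylsilyl)oxy]oct-7-enoate | C=C(C)C(=O)[C@H](C)[C@@H](O[Si](C)(C)C(C)(C)C)[C@@H](C)[C@@H](C)OC(=O)[C@H](C)[C@@H](O[Si](C)(C)C(C)(C)C)[C@H](C)[C@@H](O[Si](CC)(CC)CC)[C@@H](C)C=C | intermediate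
24 | (7E)-3,11-bis-O-(tert-butyldimethylsilyl)-5-O-(triethylsilyl)-7,8-didehydro-8,8a-deoxyoleandolide (all stereocentres as in the target) | O=C1[C@H](C)[C@@H](O[Si](C)(C)C(C)(C)C)[C@H](C)[C@@H](O[Si](CC)(CC)CC)[C@@H](C)/C=C(\C)C(=O)[C@H](C)[C@@H](O[Si](C)(C)C(C)(C)C)[C@@H](C)[C@@H](C)O1 | intermediate
25 | (7E)-3,11-bis-O-(tert-butyldimethylsilyl)-7,8-didehydro-8,8a-deoxyoleandolide | O=C1[C@H](C)[C@@H](O[Si](C)(C)C(C)(C)C)[C@H](C)[C@@H](O)[C@@H](C)/C=C(\C)C(=O)[C@H](C)[C@@H](O[Si](C)(C)C(C)(C)C)[C@@H](C)[C@@H](C)O1 | intermediate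
26 | 3,11-bis-O-(tert-butyldimethylsilyl)-8,8a-deoxyoleandolide | O=C1[C@H](C)[C@@H](O[Si](C)(C)C(C)(C)C)[C@H](C)[C@@H](O)[C@@H](C)C[C@@H](C)C(=O)[C@H](C)[C@@H](O[Si](C)(C)C(C)(C)C)[C@@H](C)[C@@H](C)O1 | intermediate
27 | 8,8a-deoxyoleandolide, (2R,3S,4R,5S,6S,8R,10R,11S,12R,13R) | C[C@@H]1[C@@H](O)[C@@H](C)C[C@@H](C)C(=O)[C@H](C)[C@@H](O)[C@@H](C)[C@@H](C)OC(=O)[C@H](C)[C@H]1O | target

Total step count: 18. Longest linear sequence: 12 steps (steps 1–7, then 14–18).

Steps most likely to fail:

Step 15 (ring-closing metathesis). The ring closure may lose out to oligomerisation, or the C7 alkylidene may fail to engage the hindered, electron-poor isopropenyl ketone before the catalyst decays at high dilution. Fallback: the C7=C8 bond would be made between the fragments at high concentration and the ring closed at the lactone instead. Cross-metathesis of acid 12 with an excess of enone alcohol 21 (same ruthenium catalyst, toluene, 0.2 M, 80 °C) would give the (E)-configured seco acid F1. Yamaguchi macrolactonisation of seco acid F1 at high dilution (2,4,6-Cl3C6H2COCl, Et3N, THF; then DMAP, toluene) would come back to the route at 24.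

Step 17 (directed hydrogenation). Delivery of hydrogen from the C5 hydroxyl may be overridden by the ring conformation, giving poor facial selectivity at C8, or the hindered trisubstituted enone may reduce slowly. Fallback: reagent control in place of substrate direction, on the fully silylated enone. Asymmetric hydrogenation of 24 with a chiral iridium N,P catalyst, [Ir(cod)(L*)][B(C6H3-3,5-(CF3)2)4] with L* = one antipode of 4-tert-butyl-2-[2-(diphenylphosphino)phenyl]-4,5-dihydrooxazole (the matched antipode to be found by trial), H2, CH2Cl2, would give the saturated macrolide F2. Global desilylation of macrolide F2 with HF·pyridine would come back to the route at 27.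

Step 11 (aldol addition of the enone). The substrate-controlled addition may show poor facial selectivity (Felkin instead of anti-Felkin attack), or the cross-conjugated enolate may oligomerise. Fallback: auxiliary control. Evans syn-aldol reaction of aldehyde 16 with boron enolate 3, made from imide 1, would give the aldol adduct F3 with C10 and C11 set by the auxiliary. Transamidation (AlMe3, MeONHMe·HCl, CH2Cl2) would give the Weinreb amide F4, and excess isopropenylmagnesium bromide (THF, 0 °C) would convert Weinreb amide F4 into the β-hydroxy enone, returning to the route at 19.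

Further compounds
F1 | step 15 | (2R,3S,4R,5S,6S,7E,10R,11S,12S,13R)-3,11-bis[(tert-butyldimethylsilyl)oxy]-13-hydroxy-2,4,6,8,10,12-hexamethyl-9-oxo-5-[(triethylsilyl)oxy]tetradec-7-enoic acid | OC(=O)[C@H](C)[C@@H](O[Si](C)(C)C(C)(C)C)[C@H](C)[C@@H](O[Si](CC)(CC)CC)[C@@H](C)/C=C(\C)C(=O)[C@H](C)[C@@H](O[Si](C)(C)C(C)(C)C)[C@@H](C)[C@@H](C)O
F2 | step 17 | 3,11-bis-O-(tert-butyldimethylsilyl)-5-O-(triethylsilyl)-8,8a-deoxyoleandolide | O=C1[C@H](C)[C@@H](O[Si](C)(C)C(C)(C)C)[C@H](C)[C@@H](O[Si](CC)(CC)CC)[C@@H](C)C[C@@H](C)C(=O)[C@H](C)[C@@H](O[Si](C)(C)C(C)(C)C)[C@@H](C)[C@@H](C)O1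
F3 | step 11 | (R)-4-benzyl-3-[(2R,3S,4R,5R)-3-hydroxy-5-[(4-methoxybenzyl)oxy]-2,4-dimethylhexanoyl]-1,3-oxazolidin-2-one | O=C(N1[C@H](Cc2ccccc2)COC1=O)[C@H](C)[C@@H](O)[C@@H](C)[C@@H](C)OCc1ccc(OC)cc1
F4 | step 11 | (2R,3S,4R,5R)-3-hydroxy-N-methoxy-5-[(4-methoxybenzyl)oxy]-N,2,4-trimethylhexanamide | CON(C)C(=O)[C@H](C)[C@@H](O)[C@@H](C)[C@@H](C)OCc1ccc(OC)cc1
A1 | direct plan | (2R,3S,4R,5S,6S,8R)-3,5-bis[(tert-butyldimethylsilyl)oxy]-2,4,6,8-tetramethyl-9-oxoundecanoic acid | OC(=O)[C@H](C)[C@@H](O[Si](C)(C)C(C)(C)C)[C@H](C)[C@@H](O[Si](C)(C)C(C)(C)C)[C@@H](C)C[C@@H](C)C(=O)CC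
A2 | direct plan | (2R,3S)-3-methyl-4-oxobutan-2-yl (2R,3S,4R,5S,6S,8R)-10-bromo-3,5-bis[(tert-butyldimethylsilyl)oxy]-2,4,6,8-tetramethyl-9-oxoundecanoate (epimers at C10) | O=C[C@@H](C)[C@@H](C)OC(=O)[C@H](C)[C@@H](O[Si](C)(C)C(C)(C)C)[C@H](C)[C@@H](O[Si](C)(C)C(C)(C)C)[C@@H](C)C[C@@H](C)C(=O)C(Br)C
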